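## Retrosynthetic overview

1. Feature used: ring A (C4a–C5–C6–C7–C8–C8a) is hexasubstituted with strictly alternating O and C substituents. These are 5-OH, 7-OMe and O1 on C8a, against the C4 acyl group on C4a and prenyl on C6 and C8. This is the substitution code of a ketene/ynol ether benzannulation.
2. Key cut: C5–C6, C7–C8 and C4a–C5. Ring A is built last, in one operation, from two partners: a vinylketene O=C5=C8(prenyl)– attached to C8a of an enantiopure 2-aryl-2,3-dihydropyran-4-one (ring C, C2 already set), and MeO–C7≡C6–prenyl. The sequence is [2+2], strain-driven 4π opening of the cyclobutenone (C5–C8 cut), then 6π closure onto C4a.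
3. This one step delivers both prenyl groups and the already differentiated free 5-OH and 7-OMe, under near-neutral conditions that leave the labile C2 centre alone.
4. The vinylketene precursor is a pyranonyl acid, made from the parent dihydropyranone by Mukaiyama–Michael addition and Saegusa–Ito re-oxidation. Ring C and C2 come from a catalytic asymmetric hetero-Diels–Alder reaction of the B-ring aldehyde.
5. Ring order: B (bought), then C (step 3), then A (step 6).

Key step: step 6

Assumption: the (S)-BINOL–Ti(IV) catalyst is taken to direct attack to the Si face of the aromatic aldehyde, as in its allylation and aldol reactions; should the chiroptical data of the pyranone show the opposite sense, (R)-BINOL is used and nothing else changes. (Prenyl = 3-methylbut-2-en-1-yl; TBS = tert-butyldimethylsilyl; TMS = trimethylsilyl.)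

## Route

Step 1
Reactants: 1 2-chloro-1,1-dimethoxyethane; 2 prenyl bromide (1-bromo-3-methylbut-2-ene)
Product: 4 1-methoxy-5-methylhex-4-en-1-yne, via lithium methoxyacetylide 3 (not isolated)
Conditions: LiNEt2 (3.0 equiv), THF, −10 °C to rt; then 2, DMPU, −78 to 0 °C; distillation
Reagents that add atoms: none
Why: Twofold base-induced β-elimination (HCl, then MeOH) from the chloroacetal and deprotonation give the metallated ynol ether 3, which is alkylated by SN2 attack on the primary allylic bromide (acetylide alkylation); the O-methyl group has no β-hydrogen, so 4 cannot lose an alkene by retro-ene reaction in the hot key step.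

Step 2
Reactants: 5 5-methylhex-4-enoic acid
Product: 6 1,1-bis(trimethylsilyloxy)-5-methylhexa-1,4-diene
Conditions: LDA (2.1 equiv), THF, 0 °C; TMSCl (2.3 equiv), 0 °C to rt; distillation
Reagents that add atoms: chlorotrimethylsilane, C[Si](C)(C)Cl
Why: Double deprotonation of the acid to its enediolate and O,O-disilylation (bis-silyl ketene acetal formation) is a general reaction of carboxylic acids, and the remote trisubstituted alkene is inert to LDA and TMSCl.

Step 3
Reactants: 7 4-(tert-butyldimethylsilyloxy)benzaldehyde; 8 (E)-1-methoxy-3-(trimethylsilyloxy)buta-1,3-diene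
Product: 10 (2S)-2-[4-(tert-butyldimethylsilyloxy)phenyl]-2,3-dihydro-4H-pyran-4-one, via open-chain aldol adduct 9 (not isolated)
Conditions: (S)-BINOL (20 mol %), Ti(OiPr)4 (10 mol %), 4 Å MS, Et2O, −20 °C; then TFA, CH2Cl2, 0 °C
Reagents that add atoms: none
Why: Catalytic asymmetric hetero-Diels–Alder reaction in its Mukaiyama-aldol/cyclisation form: the BINOL–Ti(IV) Lewis acid binds the aldehyde and shields its Re face, the diene terminus adds to the Si face and sets C2 as S in 9, and TFA closes ring C by addition–elimination (loss of MeOH) without touching the C2–O bond.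

Step 4
Reactants: 10 (2S)-2-aryl-2,3-dihydro-4H-pyran-4-one; 6 bis-silyl ketene acetal
Product: 11 trimethylsilyl 2-{(6S)-6-[4-(tert-butyldimethylsilyloxy)phenyl]-4-(trimethylsilyloxy)-5,6-dihydro-2H-pyran-2-yl}-5-methylhex-4-enoate (mixture of isomers at the pyran C2 and at the chain α-carbon)
Conditions: TMSOTf (10 mol %), CH2Cl2, −78 °C; Et3N quench, non-aqueous work-up, used crude
Reagents that add atoms: none
Why: Mukaiyama–Michael addition: catalytic silyl triflate turns the vinylogous ester into a 4-silyloxy oxocarbenium ion that is attacked at C6 by the ketene acetal carbon, silyl transfer fixes the enolate as the regiodefined C4=C5 enol silane, the aryl-bearing centre is untouched, and the two new centres (axial attack anti to the aryl group expected, α-carbon unselective) need no control because steps 5 and 6 erase them.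

Step 5
Reactants: 11 bis-silylated Michael adduct
Product: 12 2-{(2S)-2-[4-(tert-butyldimethylsilyloxy)phenyl]-4-oxo-3,4-dihydro-2H-pyran-6-yl}-5-methylhex-4-enoic acid (both epimers at the chain α-carbon)
Conditions: Pd(OAc)2 (1.05 equiv), MeCN, rt; aqueous pH 5 buffer work-up
Reagents that add atoms: none
Why: Saegusa–Ito oxidation: the palladium enolate formed at C5 from the enol silane has only the C6–H available for β-hydride elimination, so the C5=C6 bond is restored regiospecifically and away from C2/C3, and the labile trimethylsilyl ester falls to the free acid in the mildly acidic work-up.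

Step 6
Reactants: 12 pyranonyl acid; 4 1-methoxy-5-methylhex-4-en-1-yne
Product: 17 (2S)-2-[4-(tert-butyldimethylsilyloxy)phenyl]-5-hydroxy-7-methoxy-6,8-bis(3-methylbut-2-en-1-yl)chroman-4-one, via acid chloride 13 (not isolated), via vinylketene 14 (not isolated), via vinylcyclobutenone 15 (not isolated), via dienylketene 16 (not isolated)
Conditions: 1-chloro-N,N,2-trimethylpropenylamine (1.05 equiv), CH2Cl2, 0 °C; then 4 (3 equiv), iPr2NEt (1.1 equiv, slow addition), toluene, 0 to 40 °C; filtration of the ammonium salt; toluene, 100 °C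
Reagents that add atoms: none
Why: Danheiser-type vinylketene/alkynyl ether benzannulation: neutral chlorination of 12 and dehydrochlorination at the doubly activated α-C–H give vinylketene 14, whose carbonyl carbon (future C5) is attacked by the nucleophilic, prenyl-bearing carbon of ynol ether 4 (future C6), so that the [2+2] cycloaddition forms C5–C6 and C7–C8 and gives cyclobutenone 15. On heating, release of the four-ring strain drives the reversible 4π electrocyclic opening of 15 (C5–C8 is cut) to dienylketene 16, and only the isomer with the pyranone C=C turned towards the ketene is drained by a 6π electrocyclic closure that forms C5–C4a (ring A, a six-membered carbocycle closed onto the nucleophilic α-carbon of the vinylogous ester), after which tautomerisation gives the phenol chelated to C4=O. The closest known reaction type is the benzannulation of cycloalkenyl and heteroaryl vinylketenes (from cyclobutenones, diazo ketones or unsaturated acid chlorides) with 1-alkoxyalkynes to give resorcinol monoethers. No new stereocentre survives (the quaternary carbon of 15 is planarised), and C2 is carried through unchanged because nothing breaks O1–C2 or enolises C3 and the amine salt is removed before heating. The step needs regioselectivity (5-OH/7-OMe, not 5-OMe/7-OH), which is secured by the ketene/ynol ether polarity and by four-ring closure at C8 in preference to six-ring closure at C4a, and it needs chemoselectivity against oxa-6π closure to an α-pyrone, which ring C itself secures by holding C4=O trans to the ketene across C4a=C8a.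

Step 7
Reactants: 17 4'-O-TBS flavanone
Product: 18 (2S)-5-hydroxy-2-(4-hydroxyphenyl)-7-methoxy-6,8-bis(3-methylbut-2-en-1-yl)chroman-4-one (target, CNP0121058.1)
Conditions: TBAF (1.1 equiv), AcOH (1.5 equiv), THF, 0 °C
Reagents that add atoms: none
Why: Fluoride-induced cleavage of the aryl silyl ether (desilylation) is fast at 0 °C, and the acetic acid buffer protonates the 4'-phenoxide at once, so that neither retro-oxa-Michael opening through a C3 enolate nor para-quinone-methide opening of O1–C2 can scramble C2, while the prenyl groups, the chelated 5-OH and the 7-OMe are inert.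

## Compound list

1 | 2-chloro-1,1-dimethoxyethane | COC(CCl)OC | starting material
2 | prenyl bromide (1-bromo-3-methylbut-2-ene) | CC(C)=CCBr | starting material
3 | lithium methoxyacetylide | [Li]C#COC | intermediate
4 | 1-methoxy-5-methylhex-4-en-1-yne | COC#CCC=C(C)C | intermediate
5 | 5-methylhex-4-enoic acid | CC(C)=CCCC(=O)O | starting material
6 | 1,1-bis(trimethylsilyloxy)-5-methylhexa-1,4-diene | CC(C)=CCC=C(O[Si](C)(C)C)O[Si](C)(C)C | intermediate
7 | 4-(tert-butyldimethylsilyloxy)benzaldehyde | O=Cc1ccc(O[Si](C)(C)C(C)(C)C)cc1 | starting material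
8 | (E)-1-methoxy-3-(trimethylsilyloxy)buta-1,3-diene | CO/C=C/C(=C)O[Si](C)(C)C | starting material
9 | (1E,5S)-5-[4-(tert-butyldimethylsilyloxy)phenyl]-1-methoxy-5-(trimethylsilyloxy)pent-1-en-3-one | CO/C=C/C(=O)C[C@@H](c1ccc(O[Si](C)(C)C(C)(C)C)cc1)O[Si](C)(C)C | intermediate
10 | (2S)-2-[4-(tert-butyldimethylsilyloxy)phenyl]-2,3-dihydro-4H-pyran-4-one | O=C1C[C@@H](c2ccc(O[Si](C)(C)C(C)(C)C)cc2)OC=C1 | intermediate
11 | trimethylsilyl 2-{(6S)-6-[4-(tert-butyldimethylsilyloxy)phenyl]-4-(trimethylsilyloxy)-5,6-dihydro-2H-pyran-2-yl}-5-methylhex-4-enoate (isomer mixture at the two other centres) | CC(C)=CCC(C(=O)O[Si](C)(C)C)C1C=C(O[Si](C)(C)C)C[C@@H](c2ccc(O[Si](C)(C)C(C)(C)C)cc2)O1 | intermediate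
12 | 2-{(2S)-2-[4-(tert-butyldimethylsilyloxy)phenyl]-4-oxo-3,4-dihydro-2H-pyran-6-yl}-5-methylhex-4-enoic acid (α-epimers) | CC(C)=CCC(C(=O)O)C1=CC(=O)C[C@@H](c2ccc(O[Si](C)(C)C(C)(C)C)cc2)O1 | intermediate
13 | acid chloride of 12 | CC(C)=CCC(C(=O)Cl)C1=CC(=O)C[C@@H](c2ccc(O[Si](C)(C)C(C)(C)C)cc2)O1 | intermediate
14 | vinylketene: 2-{(2S)-2-aryl-4-oxo-3,4-dihydro-2H-pyran-6-yl}-5-methylhexa-1,4-dien-1-one | CC(C)=CCC(=C=O)C1=CC(=O)C[C@@H](c2ccc(O[Si](C)(C)C(C)(C)C)cc2)O1 | intermediate
15 | 3-methoxy-2,4-diprenyl-4-{(2S)-2-aryl-4-oxo-3,4-dihydro-2H-pyran-6-yl}cyclobut-2-en-1-one (both configurations at C4 of the four-membered ring) | COC1=C(CC=C(C)C)C(=O)C1(CC=C(C)C)C2=CC(=O)C[C@@H](c3ccc(O[Si](C)(C)C(C)(C)C)cc3)O2 | intermediate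
16 | dienylketene from ring opening of 15 | O=C=C(CC=C(C)C)C(OC)=C(CC=C(C)C)C1=CC(=O)C[C@@H](c2ccc(O[Si](C)(C)C(C)(C)C)cc2)O1 | intermediate
17 | (2S)-2-[4-(tert-butyldimethylsilyloxy)phenyl]-5-hydroxy-7-methoxy-6,8-diprenylchroman-4-one | COc1c(CC=C(C)C)c(O)c2c(c1CC=C(C)C)O[C@H](c1ccc(O[Si](C)(C)C(C)(C)C)cc1)CC2=O | intermediate
18 | (2S)-5-hydroxy-2-(4-hydroxyphenyl)-7-methoxy-6,8-diprenylchroman-4-one | COc1c(CC=C(C)C)c(O)c2c(c1CC=C(C)C)O[C@H](c1ccc(O)cc1)CC2=O | target

## Step count and risks

Total step count: 7. Longest linear sequence: 5 (steps 3, 4, 5, 6, 7, from aldehyde 7).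

### Steps most likely to fail

**1. Step 6 (key step).**
- What may go wrong:
  - amine-induced oligomerisation of the vinylketene before it meets the ynol ether;
  - collapse of the ketene/ynol ether zwitterion at C4a instead of C8, which would swap 5-OH and 7-OMe;
  - a [1,5]-hydrogen shift from an inward-turned prenyl CH2 in the dienylketene;
  - slow erosion of the C2 configuration on long heating.
- Fallback: it sets out from prenyl bromide 2 and comes back at 17. Ring A is bought instead of built, and C2 is set by forming the C2–C1' bond.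
  - Commercial 2,4,6-trihydroxyacetophenone is C-prenylated twice with 2 (aq. KOH, 0 °C) to 3,5-diprenylphloracetophenone F1.
  - The only non-chelated hydroxyl is methylated (MeI, 1 equiv, K2CO3, acetone) to the 4-O-methyl ether F2.
  - N,N-Dimethylformamide dimethyl acetal gives the enaminone F3.
  - F3 closes on silica gel/AcOH to 5-hydroxy-7-methoxy-6,8-diprenylchromone F4. Either ortho hydroxyl gives the same product because the A ring is locally symmetric.
  - A Rh(I)-catalysed asymmetric 1,4-addition of commercial 4-(tert-butyldimethylsilyloxy)phenylboronic acid in toluene then gives 17. It uses an electron-poor atropisomeric diphosphine, in the antipode that gives 2S.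

**2. Step 5.**
- What may go wrong:
  - protodesilylation of the trimethylsilyl enol ether before palladation, which would lose the regiocontrol;
  - binding of palladium by the carboxylate or the prenyl alkene;
  - loss of CO2 from the vinylogous β-keto acid during work-up.
- Fallback: it sets out from aldehyde 7 and bromide 2 and comes back at 12. The addition/re-oxidation detour is replaced by a Stork–Danheiser-type carbonyl transposition, so no oxidation is needed.
  - An asymmetric hetero-Diels–Alder reaction of 7 with 1,3-dimethoxy-1-(trimethylsilyloxy)buta-1,3-diene (Ti(IV)–BINOL type catalyst) gives (6S)-6-aryl-4-methoxy-5,6-dihydro-2H-pyran-2-one F5.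
  - Alkylation of the lithium enolate of tert-butyl acetate with 2 gives tert-butyl 5-methylhex-4-enoate F6.
  - The lithium enolate of F6 (2.2 equiv, −78 °C) attacks the lactone carbonyl of F5 in a Claisen-type acylation, to give the ring-opened β-keto ester F7.
  - Mild acid (PPTS, wet CH2Cl2) recloses the carbinol oxygen onto the new ketone and expels methanol, to give the pyranonyl tert-butyl ester F8.
  - TMSOTf/2,6-lutidine followed by buffer unmasks acid 12 without hydroxide.

**3. Step 1.**
- What may go wrong:
  - base-induced prototropic shift of the doubly activated CH2 of the skipped enyne into conjugation;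
  - SN2' attack on the allylic bromide;
  - hydration of the ynol ether on work-up;
  - loss by volatility.
- Fallback: it sets out from acid 5 and comes back at 4. The C–C bond is already in place, and the triple bond is made last by elimination.
  - Esterification (MeOH, cat. H2SO4) gives methyl 5-methylhex-4-enoate F9.
  - LDA followed by ClP(O)(OEt)2 gives the ketene acetal phosphate F10.
  - β-Elimination of phosphate with lithium tetramethylpiperidide at −78 °C (enol phosphate route to alkynes) gives 4.

## Further compounds

F1 | step 6 | 1-[2,4,6-trihydroxy-3,5-bis(3-methylbut-2-en-1-yl)phenyl]ethanone | CC(=O)c1c(O)c(CC=C(C)C)c(O)c(CC=C(C)C)c1O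
F2 | step 6 | 1-[2,6-dihydroxy-4-methoxy-3,5-bis(3-methylbut-2-en-1-yl)phenyl]ethanone | CC(=O)c1c(O)c(CC=C(C)C)c(OC)c(CC=C(C)C)c1O
F3 | step 6 | (E)-1-[2,6-dihydroxy-4-methoxy-3,5-bis(3-methylbut-2-en-1-yl)phenyl]-3-(dimethylamino)prop-2-en-1-one | CN(C)/C=C/C(=O)c1c(O)c(CC=C(C)C)c(OC)c(CC=C(C)C)c1O
F4 | step 6 | 5-hydroxy-7-methoxy-6,8-bis(3-methylbut-2-en-1-yl)-4H-chromen-4-one | COc1c(CC=C(C)C)c(O)c2c(c1CC=C(C)C)OC=CC2=O
F5 | step 5 | (6S)-6-[4-(tert-butyldimethylsilyloxy)phenyl]-4-methoxy-5,6-dihydro-2H-pyran-2-one | COC1=CC(=O)O[C@H](c2ccc(O[Si](C)(C)C(C)(C)C)cc2)C1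
F6 | step 5 | tert-butyl 5-methylhex-4-enoate | CC(C)=CCCC(=O)OC(C)(C)C
F7 | step 5 | tert-butyl (7S)-7-[4-(tert-butyldimethylsilyloxy)phenyl]-7-hydroxy-5-methoxy-2-(3-methylbut-2-en-1-yl)-3-oxohept-4-enoate | CC(C)=CCC(C(=O)OC(C)(C)C)C(=O)C=C(OC)C[C@@H](c1ccc(O[Si](C)(C)C(C)(C)C)cc1)O
F8 | step 5 | tert-butyl 2-{(2S)-2-[4-(tert-butyldimethylsilyloxy)phenyl]-4-oxo-3,4-dihydro-2H-pyran-6-yl}-5-methylhex-4-enoate | CC(C)=CCC(C(=O)OC(C)(C)C)C1=CC(=O)C[C@@H](c2ccc(O[Si](C)(C)C(C)(C)C)cc2)O1
F9 | step 1 | methyl 5-methylhex-4-enoate | COC(=O)CCC=C(C)C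
F10 | step 1 | diethyl 1-methoxy-5-methylhexa-1,4-dien-1-yl phosphate | CCOP(=O)(OCC)OC(OC)=CCC=C(C)C
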